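**Partner balance.** Partner is conserved, so what stands free at any moment is its charge less what the protic impurity has taken and what the products have taken, counting one partner for each.

| flask | left-handed substrate | right-handed substrate | partner | protic impurity | free catalyst | remark |
|---|---|---|---|---|---|---|
| spring | 1.5 M | 1.5 M | 1 equiv | 0.45 M | 0.34 mol% | run made earlier |
| autumn | 1.5 M | 1.5 M | 1 equiv | 0.45 M | 0.75 mol% | run made earlier |
| flask | 1.5 M | 1.5 M | 1.00 equiv | 0.450 M | 0.5 mol% |  |

| run | time / min | left-handed product / % |
|---|---|---|
| spring | 0.833 | 2.9 |
| spring | 1.50 | 3.5 |
| spring | 3.00 | 6.3 |
| spring | 5.00 | 7.3 |
| spring | 10.0 | 9.4 |
| autumn | 0.833 | 2.4 |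
| autumn | 1.50 | 3.7 |
| autumn | 3.00 | 7.8 |
| autumn | 5.00 | 13.6 |
| autumn | 10.0 | 15.8 |

(scatter of a reading: 1 percentage point)

- apparent order in free catalyst when 5.0% of the left-handed substrate and right-handed substrate together are converted (percent change of the rate of making left-handed product for one percent more free catalyst charged)
- apparent order in partner when 5.0% of the left-handed substrate and right-handed substrate together are converted (percent change of the rate of making left-handed product for one percent more partner charged)

**The chain.** The flask charges 1.50 M of partner against 0.450 M of protic impurity, a fixed amount that does not grow with the partner charged. The asked moment, 5.0% of both substrates converted, is likewise a fixed 0.150 M of product. With the impurity gone by then, 0.900 M of partner stands free. Both subtractions stay put when the charge rises, so every added percent of charge lands on this smaller remainder. Taking the rate as first order in free partner, the apparent order equals the partner leverage, the charge over what stands free at the moment looked at, here 1.67. Catalyst charge moves neither subtraction, so at fixed conversion this reckoning gives an order near 1 in free catalyst.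

**Weak link.** The runs do not time the impurity's disappearance. With the impurity untouched, the same count gives 1.11, which marks the low end. The reckoning commits to the full 1.67 by assuming that the impurity is gone before the asked moment, a matter of speed that the runs leave open.

**The forecast.** The forecast gives 0.8 in free catalyst, between 0.4 and 1.3, and 0.5 in partner, between 0 and 1.1, noting that “Partner was never varied, so its order is a guess”. The reckoning above stands higher on partner.

**The result.** The flask gives 1.1 in free catalyst and 1.7 in partner.

    partner + free catalyst + left-handed substrate → free catalyst + left-handed product (k = 0.120 M⁻² s⁻¹)
    partner + free catalyst + right-handed substrate → free catalyst + right-handed product (k = 0.0540 M⁻² s⁻¹)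
    partner + free catalyst → spent catalyst (k = 6.40 × 10⁻⁴ M⁻¹ s⁻¹)
    partner + protic impurity → quenched reagent (k = 0.0550 M⁻¹ s⁻¹)

**Leverage again.** At the start, the protic impurity uses partner 18 times as fast as the step making left-handed product does. At 10.0 min the flask holds 13.8% of left-handed product and 6.75% of right-handed product, and the same count puts the leverage at 3.45, with 29% of the charged partner still there.

The earlier runs and the new flask were generated by integration for an exercise, noise included.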